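**Retrosynthetic overview**
1. Target ⇒ (3R)-licoricidin: the hydroxyquinone is made last, by para-selective oxidation of the ring B resorcinol (the likely natural origin of the quinone).
2. Licoricidin ⇒ diprenylated isoflavone: one-flask asymmetric transfer hydrogenation (conjugate reduction, dynamic kinetic resolution at C3, C4 deoxygenation), following isoflavone → isoflavanone → isoflavanol → isoflavan.
3. Isoflavone ⇒ chalcone epoxide: a 1,2-shift puts ring B on C3 (laboratory counterpart of the isoflavone synthase migration), then ring C closes on the phenol oxygen. Nucleophilic epoxidation is used because it ignores the prenyl alkenes.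
4. Chalcone ⇒ Claisen–Schmidt union of a prenylated acetophenone (ring A, from phloroacetophenone) and a prenylated benzaldehyde (ring B, from resorcinol).
5. Ring order: rings A and B are bought as arenes, ring C is closed at the isoflavone stage, and the quinone ring is generated from ring B in the final step.

Assumption: the stereocentre in the SMILES is read as (R) at C3 of the chroman, as in natural (3R)-licoricidin.
Abbreviations: prenyl = 3-methylbut-2-en-1-yl; MOM = methoxymethyl; TsDPEN = N-(p-toluenesulfonyl)-1,2-diphenylethane-1,2-diamine.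

**Route**

Step 1
Reactants: 1 2′,4′,6′-trihydroxyacetophenone
Product: 2 1-[2,4,6-trihydroxy-3-prenylphenyl]ethan-1-one
Conditions: prenyl bromide (1.0 equiv), DBU (1.1 equiv), THF, 0 °C → rt, 16 h
Reagents that add atoms: prenyl bromide (1-bromo-3-methylbut-2-ene), CC(C)=CCBr
Why: Friedel–Crafts-type C-alkylation of the phloroglucinol phenoxide, whose two free ring positions are equivalent; DBU in THF favours C- over O-prenylation and the mono-C-prenyl product is separated from di- and O-alkylated material.

Step 2
Reactants: 2 1-[2,4,6-trihydroxy-3-prenylphenyl]ethan-1-one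
Product: 3 1-[2-hydroxy-4,6-bis(methoxymethoxy)-3-prenylphenyl]ethan-1-one
Conditions: MOMCl (2.2 equiv), DIPEA (2.5 equiv), CH2Cl2, 0 °C → rt
Reagents that add atoms: chloromethyl methyl ether (MOMCl), COCCl
Why: Williamson-type MOM protection takes the 4-OH (para to acetyl, most acidic) and the unhindered 6-OH, while the OH wedged between acetyl and prenyl stays free because it is the most hindered and is held in the hydrogen bond to the ketone.

Step 3
Reactants: 3 1-[2-hydroxy-4,6-bis(methoxymethoxy)-3-prenylphenyl]ethan-1-one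
Product: 4 1-[2-methoxy-4,6-bis(methoxymethoxy)-3-prenylphenyl]ethan-1-one
Conditions: MeI (3 equiv), K2CO3 (3 equiv), DMF, 40 °C
Reagents that add atoms: iodomethane, CI
Why: Williamson methylation of the one remaining (chelated) phenol fixes the future 5-OMe next to the prenyl group, so ring C can later close only through the other ortho oxygen and the prenyl ends at C6.

Step 4
Reactants: 5 resorcinol
Product: 6 1,3-bis(methoxymethoxy)benzene
Conditions: MOMCl (2.5 equiv), DIPEA (3 equiv), CH2Cl2, 0 °C → rt
Reagents that add atoms: chloromethyl methyl ether (MOMCl), COCCl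
Why: Williamson-type bis-MOM protection installs the two directing groups needed for the metalations in step 5.

Step 5
Reactants: 6 1,3-bis(methoxymethoxy)benzene
Product: 8 2,4-bis(methoxymethoxy)-3-prenylbenzaldehyde, via prenylarene 7 (not isolated)
Conditions: n-BuLi (1.05 equiv), THF, 0 °C, 1 h; prenyl bromide (1.0 equiv), −78 °C → rt; then n-BuLi (1.3 equiv), TMEDA, 0 °C, 1 h; DMF, 0 °C → rt; H2O
Reagents that add atoms: prenyl bromide, CC(C)=CCBr; N,N-dimethylformamide, CN(C)C=O
Why: Two directed ortho-metalations in one flask: the first lithiation occurs at C2 between the two OMOM groups and is alkylated by prenyl bromide, and the second occurs at C4 ortho to an OMOM group and is trapped with DMF (Bouveault-type formylation).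

Step 6
Reactants: 4 1-[2-methoxy-4,6-bis(methoxymethoxy)-3-prenylphenyl]ethan-1-one; 8 2,4-bis(methoxymethoxy)-3-prenylbenzaldehyde
Product: 9 (E)-1-[2-methoxy-4,6-bis(methoxymethoxy)-3-prenylphenyl]-3-[2,4-bis(methoxymethoxy)-3-prenylphenyl]prop-2-en-1-one
Conditions: KOH (5 equiv), EtOH/H2O, rt → 50 °C, 24–48 h
Reagents that add atoms: none
Why: Claisen–Schmidt aldol condensation; with no free phenol present the methyl ketone enolate forms cleanly and dehydration gives the (E)-enone.

Step 7
Reactants: 9 the (E)-chalcone
Product: 10 racemic trans-(2R*,3S*)-[3-(2,4-bis(methoxymethoxy)-3-prenylphenyl)oxiran-2-yl][2-methoxy-4,6-bis(methoxymethoxy)-3-prenylphenyl]methanone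
Conditions: 30% H2O2 (5 equiv), 2 M NaOH, MeOH/THF, 0 °C → rt
Reagents that add atoms: hydrogen peroxide, OO
Why: Weitz–Scheffer nucleophilic epoxidation, in which hydroperoxide adds only to the electron-poor enone and leaves both electron-rich prenyl alkenes untouched; the racemic trans-epoxide stereocentres are destroyed in step 8.

Step 8
Reactants: 10 the trans-chalcone epoxide
Product: 12 3-[2,4-bis(methoxymethoxy)-3-prenylphenyl]-5-methoxy-7-(methoxymethoxy)-6-prenyl-4H-chromen-4-one, via formyl ketone 11 (not isolated)
Conditions: BF3·OEt2 (2 equiv), CH2Cl2, −40 → 0 °C, 30 min; then MeOH (10 equiv), 0 °C → rt, 2 h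
Reagents that add atoms: none
Why: House–Meinwald-type chalcone oxide rearrangement, in which BF3 opens the epoxide at the benzylic carbon (cation stabilised by the 2,4-dialkoxyaryl ring B) and the aroyl group undergoes a 1,2-shift to formyl ketone 11, after which BF3/MeOH cleaves the MOM ether chelated to the ketone fastest and the freed phenol cyclodehydrates onto the formyl group to close ring C with ring B on C3.

Step 9
Reactants: 12 the tri-MOM diprenyl isoflavone
Product: 16 (3R)-licoricidin, via isoflavanone 13 (not isolated), via cis-isoflavan-4-ol 14 (not isolated), via tri-MOM isoflavan 15 (not isolated)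
Conditions: RuCl[(R,R)-TsDPEN](p-cymene) (5 mol%), HCO2H/Et3N (5:2), EtOAc, 45 °C, 24 h; then 3 M HCl in MeOH, rt, 2 h
Reagents that add atoms: none
Why: Proposed new method: Ru–H conjugate reduction of the chromone gives isoflavanone 13, whose C3 epimerises rapidly through the enol in HCO2H/Et3N; the (R,R)-catalyst delivers hydride to C4 anti to the 3-aryl group and consumes only the (3R)-ketone, giving the cis-(3R,4R)-alcohol 14 (Noyori–Ikariya transfer hydrogenation with dynamic kinetic resolution, which sets C3); the 2,4,6-trioxygenated benzylic alcohol then ionises in the formic acid medium to a quinone-methide-type oxocarbenium ion that is reduced by Ru–H to isoflavan 15 without touching C3, and HCl/MeOH finally removes the three MOM groups; the closest known reactions are the domino transfer hydrogenation/deoxygenation of isoflavanones and the transfer hydrogenation of isoflavones to cis-isoflavan-4-ols, and isolated prenyl alkenes are inert to this catalyst.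

Step 10
Reactants: 16 (3R)-licoricidin
Product: 17 2-hydroxy-5-[(3R)-7-hydroxy-5-methoxy-6-prenylchroman-3-yl]-3-prenyl-1,4-benzoquinone (target)
Conditions: (KSO3)2NO (2.5 equiv), KH2PO4 buffer (pH 6), acetone/H2O, 0 °C → rt
Reagents that add atoms: potassium nitrosodisulfonate, [K+].[K+].[O-]S(=O)(=O)N([O])S(=O)(=O)[O-]
Why: Teuber oxidation, in which the nitrosodisulfonate radical abstracts a phenolic hydrogen and a second radical couples at C5′ of ring B (the only free position para to a phenol, para to 2′-OH), loss of HN(SO3K)2 giving the 2-hydroxy-1,4-benzoquinone; ring A has no free para position and reacts more slowly, and the weakly acidic buffer leaves C3 untouched.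

**Compound list**

1 | 2′,4′,6′-trihydroxyacetophenone (phloroacetophenone) | CC(=O)c1c(O)cc(O)cc1O | starting material
2 | 1-[2,4,6-trihydroxy-3-(3-methylbut-2-en-1-yl)phenyl]ethan-1-one | CC(=O)c1c(O)cc(O)c(CC=C(C)C)c1O | intermediate
3 | 1-[2-hydroxy-4,6-bis(methoxymethoxy)-3-(3-methylbut-2-en-1-yl)phenyl]ethan-1-one | CC(=O)c1c(OCOC)cc(OCOC)c(CC=C(C)C)c1O | intermediate
4 | 1-[2-methoxy-4,6-bis(methoxymethoxy)-3-(3-methylbut-2-en-1-yl)phenyl]ethan-1-one | CC(=O)c1c(OCOC)cc(OCOC)c(CC=C(C)C)c1OC | intermediate
5 | resorcinol | Oc1cccc(O)c1 | starting material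
6 | 1,3-bis(methoxymethoxy)benzene | COCOc1cccc(OCOC)c1 | intermediate
7 | 1,3-bis(methoxymethoxy)-2-(3-methylbut-2-en-1-yl)benzene | COCOc1cccc(OCOC)c1CC=C(C)C | intermediate (not isolated)
8 | 2,4-bis(methoxymethoxy)-3-(3-methylbut-2-en-1-yl)benzaldehyde | COCOc1ccc(C=O)c(OCOC)c1CC=C(C)C | intermediate
9 | (E)-chalcone: ring A 2′-OMe, 3′-prenyl, 4′,6′-bis(OMOM); ring B 2,4-bis(OMOM), 3-prenyl | COCOc1cc(OCOC)c(C(=O)/C=C/c2ccc(OCOC)c(CC=C(C)C)c2OCOC)c(OC)c1CC=C(C)C | intermediate
10 | trans-epoxide of chalcone 9, racemic (2R*,3S*); one enantiomer drawn | COCOc1cc(OCOC)c(C(=O)[C@H]2O[C@@H]2c3ccc(OCOC)c(CC=C(C)C)c3OCOC)c(OC)c1CC=C(C)C | intermediate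
11 | 2-[2,4-bis(methoxymethoxy)-3-prenylphenyl]-3-[2-methoxy-4,6-bis(methoxymethoxy)-3-prenylphenyl]-3-oxopropanal (racemic, enolisable) | O=CC(c1ccc(OCOC)c(CC=C(C)C)c1OCOC)C(=O)c1c(OC)c(CC=C(C)C)c(OCOC)cc1OCOC | intermediate (not isolated)
12 | 3-[2,4-bis(methoxymethoxy)-3-prenylphenyl]-5-methoxy-7-(methoxymethoxy)-6-prenyl-4H-chromen-4-one | COCOc1cc2occ(-c3ccc(OCOC)c(CC=C(C)C)c3OCOC)c(=O)c2c(OC)c1CC=C(C)C | intermediate
13 | corresponding isoflavanone (chroman-4-one), C3 racemising | COCOc1cc2OCC(c3ccc(OCOC)c(CC=C(C)C)c3OCOC)C(=O)c2c(OC)c1CC=C(C)C | intermediate (not isolated)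
14 | (3R,4R)-cis-isoflavan-4-ol, 3-aryl and 4-OH cis | COCOc1cc2OC[C@@H](c3ccc(OCOC)c(CC=C(C)C)c3OCOC)[C@@H](O)c2c(OC)c1CC=C(C)C | intermediate (not isolated)
15 | (3R)-3-[2,4-bis(methoxymethoxy)-3-prenylphenyl]-5-methoxy-7-(methoxymethoxy)-6-prenylchroman | COCOc1cc2OC[C@@H](c3ccc(OCOC)c(CC=C(C)C)c3OCOC)Cc2c(OC)c1CC=C(C)C | intermediate (not isolated)
16 | (3R)-licoricidin: (3R)-3-[2,4-dihydroxy-3-prenylphenyl]-5-methoxy-6-prenylchroman-7-ol | COc1c(CC=C(C)C)c(O)cc2c1C[C@H](c1ccc(O)c(CC=C(C)C)c1O)CO2 | intermediate
17 | 2-hydroxy-5-[(3R)-7-hydroxy-5-methoxy-6-(3-methylbut-2-en-1-yl)chroman-3-yl]-3-(3-methylbut-2-en-1-yl)cyclohexa-2,5-diene-1,4-dione | COc1c(CC=C(C)C)c(O)cc2c1C[C@H](C1=CC(=O)C(O)=C(CC=C(C)C)C1=O)CO2 | target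

**Totals**
Total step count: 10. Longest linear sequence: 8 steps (steps 1, 2, 3, 6, 7, 8, 9, 10).

**Three steps most likely to fail, with fallbacks**

Step 8 (epoxide rearrangement and selective ring closure). The risks are closure of the ring B oxygen onto the formyl group to give a 3-aroylbenzofuran, premature loss of ring B MOM groups, or acid damage to the prenyl groups. The fallback sets out from chalcone 9 and follows the chalcone → flavanone → isoflavone order. Dilute HCl in MeOH/THF at 0 °C removes only the MOM ether chelated to the ketone and gives the 2′-hydroxychalcone F1. NaOAc in refluxing EtOH closes ring C by oxa-Michael addition to the racemic flavanone F2. TBSOTf/Et3N in CH2Cl2 converts it into the silyl enol ether F3. PhI(OH)OTs in CH2Cl2 at −78 °C attacks the enol ether, which is far more nucleophilic than the prenyl alkenes at this temperature; the iodane at C3 triggers the shift of ring B from C2 to C3 and loss of H3 gives isoflavone 12, where the route is rejoined.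

Step 9 (one-flask reduction, resolution and deoxygenation). The risks are slow reduction of the hindered 5-methoxy ketone, stalling at the alcohol, and loss of ee if the C4 cation eliminates to the isoflav-3-ene before hydride capture. The fallback sets out from 12. The same catalyst at 25 °C with a short reaction time is stopped at the cis-(3R,4R)-isoflavan-4-ol 14, which is isolated. 1 M HCl in MeOH then removes the MOM groups and the freed 2′-OH captures the C4 cation intramolecularly, which outruns loss of H3, giving the cis-(6aR,11aR)-pterocarpan F4. Reductive opening of the benzylic C11a–O bond with Li in NH3/THF at −78 °C, followed by NH4Cl quench, gives licoricidin 16, where the route is rejoined; the phenoxides protect the arenes and the isolated prenyl alkenes are not reduced. This is the chemical counterpart of pterocarpan reductase.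

Step 10 (chemoselective oxidation with the ring A phenol free). The risk is competing ortho-oxidation of ring A at C8 or over-oxidation. The fallback sets out from 16 and separates oxygenation from oxidation. Elbs persulfate hydroxylation (K2S2O8, aqueous KOH, 5–10 °C, argon) sulfates only the position para to a phenoxide, which exists only at C5′ of ring B, giving the licoricidin 5′-sulfate potassium salt F5. Mild hydrolysis at pH 1 and 40 °C gives the 2′,4′,5′-trihydroxy compound F6. Stirring F6 in air at pH 7 oxidises the hydroxyhydroquinone to quinone 17.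

**Further compounds**

F1 | step 8 | (E)-2′-hydroxychalcone: chalcone 9 lacking the MOM group ortho to the ketone | COCOc1cc(O)c(C(=O)/C=C/c2ccc(OCOC)c(CC=C(C)C)c2OCOC)c(OC)c1CC=C(C)C
F2 | step 8 | racemic 2-[2,4-bis(methoxymethoxy)-3-prenylphenyl]-5-methoxy-7-(methoxymethoxy)-6-prenylchroman-4-one | COCOc1cc2OC(c3ccc(OCOC)c(CC=C(C)C)c3OCOC)CC(=O)c2c(OC)c1CC=C(C)C
F3 | step 8 | tert-butyldimethylsilyl enol ether of F2 (4-silyloxy-2H-chromene) | COCOc1cc2OC(c3ccc(OCOC)c(CC=C(C)C)c3OCOC)C=C(O[Si](C)(C)C(C)(C)C)c2c(OC)c1CC=C(C)C
F4 | step 9 | cis-(6aR,11aR)-3,9-dihydroxy-1-methoxy-2,10-diprenylpterocarpan | Oc1cc2OC[C@H]3c4ccc(O)c(CC=C(C)C)c4O[C@H]3c2c(OC)c1CC=C(C)C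
F5 | step 10 | (3R)-licoricidin 5′-O-sulfate, potassium salt | COc1c(CC=C(C)C)c(O)cc2c1C[C@H](c1cc(OS(=O)(=O)[O-])c(O)c(CC=C(C)C)c1O)CO2.[K+]
F6 | step 10 | (3R)-5′-hydroxylicoricidin (2′,4′,5′-trihydroxy ring B) | COc1c(CC=C(C)C)c(O)cc2c1C[C@H](c1cc(O)c(O)c(CC=C(C)C)c1O)CO2
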